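**Retrosynthetic overview:** mulberrofuran X is a 7-geranyl-6-hydroxybenzofuran (rings A/B) bonded through C2 to C4' of an (R)-2-(2-hydroxypropan-2-yl)-2,3-dihydrobenzofuran-6-ol (rings C/D; primed locants O1', C2', C3', C3a', C4' to C7', C7a'); it is unmasked last from its tris-silyl ether.
That ether is cut in one Pd(OAc)2/norbornene operation at two bonds: the biaryl bond C2–C4' (ortho C–H heteroarylation by a 2-bromobenzofuran) and the ring bond C3'–C3a' (ipso termination by C(sp3)–H arylation of a methyl group), which opens ring D to an aryl iodide carrying an open-chain ether.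
Enabling feature: in ring D the methylene C3' sits on arene carbon C3a', and C3a' lies between the oxygen-bearing C7a' and the benzofuran-bearing C4'; an arylpalladium centred on C3a' (the iodine of 4-iodoresorcinol) therefore has exactly one free ortho C–H (C4') for the norbornene relay and, back at C3a', reaches the methyl group on C2' of the O1'-bound side chain through a six-membered palladacycle (Pd–C3a'–C7a'–O1'–C2'–C3').
The aryl iodide comes from 4-iodoresorcinol and ethyl (S)-lactate (Mitsunobu inversion sets C2' as R, MeMgBr builds the carbinol); the 2-bromobenzofuran comes from 2,4-dihydroxybenzaldehyde and geranyl bromide (C-geranylation, gem-dibromoolefination, CuI-catalysed O-vinylation).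
Order of ring formation: furan ring B first (step 4), dihydrofuran ring D second (step 9); benzene rings A and C are bought.

Key step: step 9

Remark on the chemistry: the stereocentre C2' of the target is read as (R) (CIP order O1' > C(CH3)2OH > C3' > H). Geranyl = (2E)-3,7-dimethylocta-2,6-dien-1-yl; TIPS = triisopropylsilyl; TES = triethylsilyl.

**Route**

Step 1
Reactants: 1 2,4-dihydroxybenzaldehyde; 2 geranyl bromide
Product: 3 3-geranyl-2,4-dihydroxybenzaldehyde
Conditions: KOH (1.1 equiv), H2O, 0 °C to rt; then aq. HCl
Reagents that add atoms: none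
Why: Phenoxide C-allylation: in water the hydrogen-bonded ambident resorcinolate of 1 should attack geranyl bromide by SN2 through its doubly activated C3 (between the two oxygens), which gives the linear geranyl group with the E alkene untouched.

Step 2
Reactants: 3 3-geranyl-2,4-dihydroxybenzaldehyde
Product: 4 3-geranyl-2-hydroxy-4-(triisopropylsilyloxy)benzaldehyde
Conditions: TIPSCl (1.1 equiv), imidazole (2.2 equiv), DMF, 0 °C to rt
Reagents that add atoms: triisopropylsilyl chloride, CC(C)[Si](Cl)(C(C)C)C(C)C
Why: Chemoselective silyl ether formation: the 2-hydroxyl is tied up in a hydrogen bond to the aldehyde and flanked on both sides, so the bulky silyl chloride should react only at the 4-hydroxyl.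

Step 3
Reactants: 4 3-geranyl-2-hydroxy-4-(triisopropylsilyloxy)benzaldehyde
Product: 5 2-(2,2-dibromoethenyl)-6-geranyl-5-(triisopropylsilyloxy)phenol
Conditions: CBr4 (3 equiv), PPh3 (6 equiv), Et3N (3 equiv), CH2Cl2, 0 °C
Reagents that add atoms: carbon tetrabromide, BrC(Br)(Br)Br
Why: Ramirez gem-dibromoolefination (the first half of the Corey–Fuchs sequence): the ylide Ph3P=CBr2 made in situ should convert the aldehyde into the 1,1-dibromoalkene, with excess reagent and Et3N making up for the acidic phenol while the trisubstituted alkenes and the silyl ether stay inert.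

Step 4
Reactants: 5 2-(2,2-dibromoethenyl)-6-geranyl-5-(triisopropylsilyloxy)phenol
Product: 6 2-bromo-7-geranyl-6-(triisopropylsilyloxy)-1-benzofuran
Conditions: CuI (5 mol%), K3PO4 (2 equiv), THF, 80 °C
Reagents that add atoms: none
Why: Copper-catalysed intramolecular Ullmann-type O-vinylation: the phenoxide should displace one bromine of the gem-dibromoalkene in a five-membered ring closure that forms the O1–C2 bond and leaves the second bromine as the C2–Br handle.

Step 5
Reactants: 7 4-iodoresorcinol (4-iodobenzene-1,3-diol)
Product: 8 2-iodo-5-(triisopropylsilyloxy)phenol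
Conditions: TIPSCl (1.05 equiv), imidazole (2.2 equiv), CH2Cl2, −20 °C to 0 °C
Reagents that add atoms: triisopropylsilyl chloride, CC(C)[Si](Cl)(C(C)C)C(C)C
Why: Site-selective silyl ether formation: the hydroxyl para to iodine is unhindered whereas the one ortho to the large iodine atom is shielded, so one equivalent of the bulky silyl chloride should protect only the former.

Step 6
Reactants: 8 2-iodo-5-(triisopropylsilyloxy)phenol; 9 ethyl (S)-lactate
Product: 10 ethyl (2R)-2-[2-iodo-5-(triisopropylsilyloxy)phenoxy]propanoate
Conditions: PPh3 (1.5 equiv), DIAD (1.5 equiv), THF, 0 °C to rt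
Reagents that add atoms: none
Why: Mitsunobu etherification: the phenol should displace the activated secondary hydroxyl of (S)-lactate by SN2 with clean inversion, which sets the future C2' as (R).

Step 7
Reactants: 10 ethyl (2R)-2-[2-iodo-5-(triisopropylsilyloxy)phenoxy]propanoate
Product: 12 (3R)-3-[2-iodo-5-(triisopropylsilyloxy)phenoxy]-2-methylbutan-2-ol, via methyl ketone 11 (not isolated)
Conditions: MeMgBr (3.5 equiv), THF, −20 °C to 0 °C; then aq. NH4Cl
Reagents that add atoms: methylmagnesium bromide, C[Mg]Br
Why: Double Grignard addition to the ester should give the tertiary alcohol without touching the stereocentre, because addition outruns enolization at low temperature and MeMgBr does not exchange with the aryl iodide under these conditions.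

Step 8
Reactants: 12 (3R)-3-[2-iodo-5-(triisopropylsilyloxy)phenoxy]-2-methylbutan-2-ol
Product: 13 triethyl{[(3R)-3-[2-iodo-5-(triisopropylsilyloxy)phenoxy]-2-methylbutan-2-yl]oxy}silane
Conditions: TESOTf (1.5 equiv), 2,6-lutidine (3 equiv), CH2Cl2, −78 °C to 0 °C
Reagents that add atoms: triethylsilyl trifluoromethanesulfonate, CC[Si](CC)(CC)OS(=O)(=O)C(F)(F)F
Why: Silyl ether formation at the hindered tertiary alcohol with the silyl triflate masks the hydroxyl, which would otherwise offer the arylpalladium of the next step a competing C–O bond-forming termination.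

Step 9
Reactants: 13 triethyl{[(3R)-3-[2-iodo-5-(triisopropylsilyloxy)phenoxy]-2-methylbutan-2-yl]oxy}silane; 6 2-bromo-7-geranyl-6-(triisopropylsilyloxy)-1-benzofuran (1.2 equiv)
Product: 15 (2R)-4-[7-geranyl-6-(triisopropylsilyloxy)-1-benzofuran-2-yl]-2-[2-(triethylsilyloxy)propan-2-yl]-6-(triisopropylsilyloxy)-2,3-dihydro-1-benzofuran, via arylpalladium bromide 14 (not isolated)
Conditions: Pd(OAc)2 (10 mol%), PCy3·HBF4 (20 mol%), norbornene (1.0 equiv), PivOH (30 mol%), Cs2CO3 (3 equiv), 1,4-dioxane, 100 °C then 130 °C, sealed tube
Reagents that add atoms: none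
Why: Proposed new method: zerovalent palladium should insert into the C–I bond of 13 (faster than into the C–Br bond of 6), norbornene insertion and carbonate-assisted palladation of the only free ortho C–H (C4'–H) should give the divalent aryl–norbornyl palladacycle, oxidative addition of the α-oxygen-activated C2–Br bond of 6 to it (tetravalent palladium) and aryl–aryl reductive elimination should form the C2–C4' bond, and, both ortho positions now being occupied, β-carbon elimination should expel norbornene to leave arylpalladium bromide 14 at C3a'. In 14 pivalate-assisted concerted metalation–deprotonation of the methyl group on C2' should give the six-membered palladacycle Pd–C3a'–C7a'–O1'–C2'–C3', and C(sp2)–C(sp3) reductive elimination should form the C3'–C3a' bond and return zerovalent palladium. The closest known reaction types are the Catellani ortho-arylation of ortho-substituted aryl iodides with aryl bromides (extended here to an electron-rich 2-bromobenzofuran) and the palladium-catalysed intramolecular C(sp3)–H arylation of 2-haloaryl alkyl ethers to 2,3-dihydrobenzofurans (used here as the ipso termination in place of a Heck or Suzuki step). One ring is closed, the five-membered dihydrofuran ring D, by reductive elimination from the six-membered palladacycle, so that O1', C7a', C3a', C3' and C2' end up in the ring and the carbinol stays exocyclic. No stereocentre is formed: C2' (R) was set in step 6, its tertiary C–H is not a site of metalation under these conditions, and it is carried through unchanged. The step needs site selectivity on the arene (secured by the position of iodine, which leaves C4'–H as the only ortho C–H, and by the ortho alkoxy group, which enforces aryl–aryl coupling and norbornene extrusion), the right order of events (norbornene insertion into the arylpalladium iodide is far faster than methyl C–H cleavage, so ring closure waits for the arylation) and methyl selectivity (the C2' methyl gives a six-membered palladacycle, the carbinol methyls would need a seven-membered one, and palladation of benzofuran C3–H gives only a five-membered palladacycle that cannot eliminate productively and should revert).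

Step 10
Reactants: 15 (2R)-4-[7-geranyl-6-(triisopropylsilyloxy)-1-benzofuran-2-yl]-2-[2-(triethylsilyloxy)propan-2-yl]-6-(triisopropylsilyloxy)-2,3-dihydro-1-benzofuran
Product: 16 mulberrofuran X
Conditions: TBAF (5 equiv), THF, 0 °C to rt; then aq. NH4Cl
Reagents that add atoms: none
Why: Fluoride-mediated global desilylation: the two aryl silyl ethers and the tertiary triethylsilyl ether should be cleaved by fluoride attack at silicon under conditions that leave the geranyl alkenes, the benzofuran and the C2' stereocentre untouched.

**Compound list**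

1 | 2,4-dihydroxybenzaldehyde | O=Cc1ccc(O)cc1O | starting material
2 | geranyl bromide, (2E)-1-bromo-3,7-dimethylocta-2,6-diene | CC(C)=CCC/C(C)=C/CBr | starting material
3 | 3-geranyl-2,4-dihydroxybenzaldehyde | CC(C)=CCC/C(C)=C/Cc1c(O)ccc(C=O)c1O | intermediate
4 | 3-geranyl-2-hydroxy-4-(triisopropylsilyloxy)benzaldehyde | CC(C)=CCC/C(C)=C/Cc1c(O[Si](C(C)C)(C(C)C)C(C)C)ccc(C=O)c1O | intermediate
5 | 2-(2,2-dibromoethenyl)-6-geranyl-5-(triisopropylsilyloxy)phenol | CC(C)=CCC/C(C)=C/Cc1c(O[Si](C(C)C)(C(C)C)C(C)C)ccc(C=C(Br)Br)c1O | intermediate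
6 | 2-bromo-7-geranyl-6-(triisopropylsilyloxy)-1-benzofuran | CC(C)=CCC/C(C)=C/Cc1c(O[Si](C(C)C)(C(C)C)C(C)C)ccc2cc(Br)oc12 | intermediate
7 | 4-iodoresorcinol (4-iodobenzene-1,3-diol) | Oc1ccc(I)c(O)c1 | starting material
8 | 2-iodo-5-(triisopropylsilyloxy)phenol | Oc1cc(O[Si](C(C)C)(C(C)C)C(C)C)ccc1I | intermediate
9 | ethyl (S)-lactate, ethyl (2S)-2-hydroxypropanoate | C[C@H](O)C(=O)OCC | starting material
10 | ethyl (2R)-2-[2-iodo-5-(triisopropylsilyloxy)phenoxy]propanoate | C[C@@H](Oc1cc(O[Si](C(C)C)(C(C)C)C(C)C)ccc1I)C(=O)OCC | intermediate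
11 | (3R)-3-[2-iodo-5-(triisopropylsilyloxy)phenoxy]butan-2-one (methyl ketone, not isolated) | C[C@@H](Oc1cc(O[Si](C(C)C)(C(C)C)C(C)C)ccc1I)C(C)=O | intermediate
12 | (3R)-3-[2-iodo-5-(triisopropylsilyloxy)phenoxy]-2-methylbutan-2-ol | C[C@@H](Oc1cc(O[Si](C(C)C)(C(C)C)C(C)C)ccc1I)C(C)(C)O | intermediate
13 | triethyl{[(3R)-3-[2-iodo-5-(triisopropylsilyloxy)phenoxy]-2-methylbutan-2-yl]oxy}silane | C[C@@H](Oc1cc(O[Si](C(C)C)(C(C)C)C(C)C)ccc1I)C(C)(C)O[Si](CC)(CC)CC | intermediate
14 | bromo{2-[7-geranyl-6-(triisopropylsilyloxy)-1-benzofuran-2-yl]-6-{[(2R)-3-methyl-3-(triethylsilyloxy)butan-2-yl]oxy}-4-(triisopropylsilyloxy)phenyl}palladium (arylpalladium bromide, phosphine ligand not drawn, not isolated) | C[C@@H](Oc1cc(O[Si](C(C)C)(C(C)C)C(C)C)cc(-c2cc3ccc(O[Si](C(C)C)(C(C)C)C(C)C)c(C/C=C(\C)CCC=C(C)C)c3o2)c1[Pd]Br)C(C)(C)O[Si](CC)(CC)CC | intermediate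
15 | (2R)-4-[7-geranyl-6-(triisopropylsilyloxy)-1-benzofuran-2-yl]-2-[2-(triethylsilyloxy)propan-2-yl]-6-(triisopropylsilyloxy)-2,3-dihydro-1-benzofuran | CC(C)=CCC/C(C)=C/Cc1c(O[Si](C(C)C)(C(C)C)C(C)C)ccc2cc(-c3cc(O[Si](C(C)C)(C(C)C)C(C)C)cc4c3C[C@H](C(C)(C)O[Si](CC)(CC)CC)O4)oc12 | intermediate
16 | mulberrofuran X, (2R)-4-(7-geranyl-6-hydroxy-1-benzofuran-2-yl)-2-(2-hydroxypropan-2-yl)-2,3-dihydro-1-benzofuran-6-ol | CC(C)=CCC/C(C)=C/Cc1c(O)ccc2cc(-c3cc(O)cc4c3C[C@H](C(C)(C)O)O4)oc12 | target

**Totals**

Total step count: 10.
Longest linear sequence: 6 steps (steps 5, 6, 7, 8, 9, 10; the other branch, steps 1, 2, 3, 4, 9, 10, is equally long).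
Starting materials 1, 2, 7 and 9 are catalogue compounds.

**Steps most likely to fail**

Step 9 (Proposed new method). Three processes may defeat it:
- Oxidative addition of the electron-rich, unactivated 2-bromobenzofuran to the divalent palladacycle may be too slow, so that the palladacycle decays by norbornene-retaining reductive elimination.
- After norbornene extrusion the arylpalladium may be drained by 1,4-palladium migration to benzofuran C3 or by norbornene re-insertion before the slower methyl C–H cleavage.
- If norbornene insertion lags, premature cyclization without arylation would occur.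

The fallback uses known reaction types and reverses the order, ring closure first and fragment union second. It sets out from 13. Norbornene-free palladium-catalysed intramolecular C(sp3)–H arylation (Pd(OAc)2, PCy3·HBF4, PivOH, Cs2CO3, mesitylene, 135 °C) should close ring D through the same C3'–C3a' bond and give (2R)-2-[2-(triethylsilyloxy)propan-2-yl]-6-(triisopropylsilyloxy)-2,3-dihydro-1-benzofuran F1. Iridium-catalysed C–H borylation ([Ir(OMe)(cod)]2, 4,4'-di-tert-butyl-2,2'-bipyridine, B2pin2, THF, 80 °C) should then take place at C4'–H, the only arene C–H without a neighbouring oxygen substituent (C5'–H and C7'–H are shielded by the triisopropylsilyloxy group; C4'–H is flanked only by the tied-back ring methylene), to give (2R)-4-(4,4,5,5-tetramethyl-1,3,2-dioxaborolan-2-yl)-2-[2-(triethylsilyloxy)propan-2-yl]-6-(triisopropylsilyloxy)-2,3-dihydro-1-benzofuran F2. Suzuki–Miyaura coupling of F2 with 6 (PdCl2(dppf), K3PO4, dioxane/H2O, 80 °C) comes back to the route at 15.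

Step 1. The ambident resorcinolate may be alkylated at oxygen, at C5 or twice, so that site selectivity for C3 and conversion are poor. The fallback replaces phenoxide alkylation by directed ortho-metalation and sets out from 1. Double protection (MOMCl, i-Pr2NEt, CH2Cl2) should give 2,4-bis(methoxymethoxy)benzaldehyde F3. In situ masking of the aldehyde as its α-amino alkoxide with lithium 4-methylpiperazin-1-ide and lithiation between the two acetal oxygens (n-BuLi, THF, −20 °C) should give the C3-lithiated lithium α-(4-methylpiperazin-1-yl)alkoxide of 2,4-bis(methoxymethoxy)benzaldehyde F4. In the presence of CuBr·SMe2, F4 should be allylated by 2 and give, after aqueous work-up, 3-geranyl-2,4-bis(methoxymethoxy)benzaldehyde F5. Mild acetal cleavage (HCl, MeOH, rt) comes back to the route at 3.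

Step 3. The basic ylide may deprotonate the free phenol; the phenoxide then deactivates the aldehyde and consumes reagent, and the olefination stalls. The fallback builds the furan ring from an alkyne and introduces bromine afterwards; it sets out from 4 and bypasses 5. Seyferth–Gilbert homologation (dimethyl (1-diazo-2-oxopropyl)phosphonate, K2CO3, MeOH, rt) should give 2-ethynyl-6-geranyl-5-(triisopropylsilyloxy)phenol F6. CuI-catalysed 5-endo-dig cycloisomerization (CuI, Et3N, DMF, 60 °C) should give 7-geranyl-6-(triisopropylsilyloxy)-1-benzofuran F7. Deprotonation at C2 (n-BuLi, THF, −78 °C) should give 7-geranyl-2-lithio-6-(triisopropylsilyloxy)-1-benzofuran F8, and bromination of F8 with 1,2-dibromotetrachloroethane comes back to the route at 6.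

**Further compounds**

F1 | step 9 | (2R)-2-[2-(triethylsilyloxy)propan-2-yl]-6-(triisopropylsilyloxy)-2,3-dihydro-1-benzofuran | c1cc(O[Si](C(C)C)(C(C)C)C(C)C)cc2c1C[C@H](C(C)(C)O[Si](CC)(CC)CC)O2
F2 | step 9 | (2R)-4-(4,4,5,5-tetramethyl-1,3,2-dioxaborolan-2-yl)-2-[2-(triethylsilyloxy)propan-2-yl]-6-(triisopropylsilyloxy)-2,3-dihydro-1-benzofuran | CC1(C)OB(OC1(C)C)c1cc(O[Si](C(C)C)(C(C)C)C(C)C)cc2c1C[C@H](C(C)(C)O[Si](CC)(CC)CC)O2
F3 | step 1 | 2,4-bis(methoxymethoxy)benzaldehyde | COCOc1ccc(C=O)c(OCOC)c1
F4 | step 1 | C3-lithiated lithium α-(4-methylpiperazin-1-yl)alkoxide of 2,4-bis(methoxymethoxy)benzaldehyde (not isolated) | COCOc1ccc(C(O[Li])N2CCN(C)CC2)c(OCOC)c1[Li]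
F5 | step 1 | 3-geranyl-2,4-bis(methoxymethoxy)benzaldehyde | CC(C)=CCC/C(C)=C/Cc1c(OCOC)ccc(C=O)c1OCOC
F6 | step 3 | 2-ethynyl-6-geranyl-5-(triisopropylsilyloxy)phenol | CC(C)=CCC/C(C)=C/Cc1c(O[Si](C(C)C)(C(C)C)C(C)C)ccc(C#C)c1O
F7 | step 3 | 7-geranyl-6-(triisopropylsilyloxy)-1-benzofuran | CC(C)=CCC/C(C)=C/Cc1c(O[Si](C(C)C)(C(C)C)C(C)C)ccc2ccoc12
F8 | step 3 | 7-geranyl-2-lithio-6-(triisopropylsilyloxy)-1-benzofuran (not isolated) | CC(C)=CCC/C(C)=C/Cc1c(O[Si](C(C)C)(C(C)C)C(C)C)ccc2cc([Li])oc12
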